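**Retrosynthetic overview**
1. The pyrrole is the only ring and is built last in one Barton–Zard operation. C2–C3 forms by intermolecular Michael addition of methyl isocyanoacetate to (E)-1-nitrohenicos-1-ene, C4–C5 forms by closure of the nitronate onto the isocyanide carbon, and loss of HNO2 aromatises the ring.
2. The nitroalkene is not handled as such. It is released in situ from the storable 1-nitrohenicosan-2-yl acetate.
3. That acetate comes from the nitro alcohol made by a Henry (nitroaldol) reaction of icosanal with nitromethane.
4. Icosanal comes from cheap icosan-1-ol (arachidyl alcohol). Its C19 tail becomes the nonadecyl group and its carbonyl carbon becomes ring carbon C3.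

Assumption: the target (C25H45NO2) has no stereocentre, so no enantiocontrol is needed. The stereocentres of the intermediates are formed racemic and are erased on aromatisation.

**Route**

Step 1
Reactants: 1 icosan-1-ol
Product: 2 icosanal
Conditions: TEMPO (10 mol %), PhI(OAc)2 (1.1 equiv), CH2Cl2, 25–30 °C, 4 h; aq. Na2S2O3/NaHCO3 wash
Reagents that add atoms: none
Why: The TEMPO/PhI(OAc)2 oxoammonium oxidation (Piancatelli–Margarita type) of a primary alcohol stops at the aldehyde in the absence of water, 1 carries no other functional group, and no stereocentre is formed.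

Step 2
Reactants: 2 icosanal; 3 nitromethane
Product: 4 (±)-1-nitrohenicosan-2-ol
Conditions: MeNO2 (10 equiv), KOtBu (10 mol %), THF/t-BuOH 1:1, 0 °C to rt, 6 h; AcOH quench
Reagents that add atoms: none
Why: In this Henry (nitroaldol) reaction the nitronate of the large excess of nitromethane adds to the unhindered aldehyde faster than the aldehyde self-condenses, and the new carbinol centre is formed racemic, which does not matter because it becomes an sp2 ring carbon in step 4.

Step 3
Reactants: 4 (±)-1-nitrohenicosan-2-ol
Product: 5 (±)-1-nitrohenicosan-2-yl acetate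
Conditions: Ac2O (1.5 equiv), conc. H2SO4 (cat.), CH2Cl2, 0 °C to rt, 2 h
Reagents that add atoms: acetic anhydride, CC(=O)OC(C)=O
Why: Acid-catalysed O-acetylation avoids the base that would trigger premature E1cB elimination and gives a stable, non-polymerising precursor of the nitroalkene without touching the stereocentre.

Step 4
Reactants: 5 (±)-1-nitrohenicosan-2-yl acetate; 6 methyl isocyanoacetate
Product: 10 methyl 3-nonadecyl-1H-pyrrole-2-carboxylate, via nitroalkene 7 (not isolated), via Michael adduct 8 (not isolated), via nitropyrroline 9 (not isolated)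
Conditions: 6 (1.1 equiv), DBU (2.2 equiv, slow addition), THF, 0 °C to rt, 16 h
Reagents that add atoms: none
Why: In this Barton–Zard pyrrole synthesis DBU eliminates AcOH (E1cB) to release 7 at low concentration, the isocyanoacetate anion adds to it in an intermolecular Michael addition (C2–C3 bond), the nitronate closes onto the isocyanide carbon (5-endo-dig, C4–C5 bond), and loss of HNO2 with tautomerisation aromatises the ring, which erases all transient stereocentres and places the alkyl group regiospecifically at C3 next to the ester, while the methyl ester is safe towards non-nucleophilic DBU.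

**Compound list**
1 | icosan-1-ol (arachidyl alcohol) | CCCCCCCCCCCCCCCCCCCCO | starting material
2 | icosanal | CCCCCCCCCCCCCCCCCCCC=O | intermediate
3 | nitromethane | C[N+](=O)[O-] | starting material
4 | (±)-1-nitrohenicosan-2-ol | CCCCCCCCCCCCCCCCCCCC(O)C[N+](=O)[O-] | intermediate
5 | (±)-1-nitrohenicosan-2-yl acetate | CCCCCCCCCCCCCCCCCCCC(C[N+](=O)[O-])OC(C)=O | intermediate
6 | methyl isocyanoacetate | [C-]#[N+]CC(=O)OC | starting material
7 | (E)-1-nitrohenicos-1-ene (not isolated) | CCCCCCCCCCCCCCCCCCC/C=C/[N+](=O)[O-] | intermediate
8 | methyl 2-isocyano-3-(nitromethyl)docosanoate (diastereomer mixture, racemic, not isolated) | CCCCCCCCCCCCCCCCCCCC(C[N+](=O)[O-])C([N+]#[C-])C(=O)OC | intermediate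
9 | methyl 4-nitro-3-nonadecyl-3,4-dihydro-2H-pyrrole-2-carboxylate (diastereomer mixture, racemic, not isolated) | CCCCCCCCCCCCCCCCCCCC1C(C=NC1C(=O)OC)[N+](=O)[O-] | intermediate
10 | methyl 3-nonadecyl-1H-pyrrole-2-carboxylate | CCCCCCCCCCCCCCCCCCCc1cc[nH]c1C(=O)OC | target

**Total step count:** 4
**Longest linear sequence:** 4 (1 → 2 → 4 → 5 → 10)

**Three steps most likely to fail**

Step 4. The α-unsubstituted nitroalkene 7 can oligomerise or take up a second nucleophile before ring closure, which lowers the yield. The fallback sets out from 2 and comes back at 10, and builds the ring by the tosylglycinate (Kenner-type) pyrrole synthesis instead. CH2=CHMgBr is added to icosanal 2 in THF at 0 °C to give racemic docos-1-en-3-ol F1. Dess–Martin periodinane in CH2Cl2 oxidises it to docos-1-en-3-one F2, which is used at once. Methyl N-tosylglycinate and DBU in THF then effect aza-Michael addition and intramolecular aldol closure to methyl 3-hydroxy-3-nonadecyl-1-tosylpyrrolidine-2-carboxylate F3. POCl3/pyridine dehydrates it to methyl 3-nonadecyl-1-tosyl-2,5-dihydro-1H-pyrrole-2-carboxylate F4. DBU in THF finally expels p-toluenesulfinate and the product tautomerises to 10.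

Step 2. The enolisable aldehyde can self-condense, and the nitro alcohol can dehydrate and take up a second nitromethane to give a 1,3-dinitro compound. The fallback sets out from 2 and comes back at 7, and avoids the nitroaldol altogether. Wittig methylenation of 2 (Ph3PCH3Br, KOtBu, THF, 0 °C) gives henicos-1-ene F5. Radical nitration with AgNO2 and TEMPO (4 Å molecular sieves, 1,2-dichloroethane, 70 °C) gives (E)-nitroalkene 7. Here 7 is isolated and taken into the pyrrole formation with 6 and 1.1 equiv of DBU.

Step 3. Partial elimination during acetylation or work-up can give mixtures of 5 and 7 that are awkward to purify. The fallback sets out from 4 and comes back at 7, and drops the masked nitroalkene in favour of deliberate dehydration. MsCl and Et3N (2.2 equiv) in CH2Cl2 at −10 °C convert 4 into 1-nitrohenicosan-2-yl methanesulfonate F6. F6 eliminates in the same flask to 7. After a quick filtration through silica, 7 is used at once with 6 and 1.1 equiv of DBU to give 10.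

**Further compounds**
F1 | step 4 | (±)-docos-1-en-3-ol | CCCCCCCCCCCCCCCCCCCC(O)C=C
F2 | step 4 | docos-1-en-3-one | CCCCCCCCCCCCCCCCCCCC(=O)C=C
F3 | step 4 | methyl 3-hydroxy-3-nonadecyl-1-tosylpyrrolidine-2-carboxylate (diastereomer mixture, racemic) | CCCCCCCCCCCCCCCCCCCC1(O)CCN(C1C(=O)OC)S(=O)(=O)c1ccc(C)cc1
F4 | step 4 | (±)-methyl 3-nonadecyl-1-tosyl-2,5-dihydro-1H-pyrrole-2-carboxylate | CCCCCCCCCCCCCCCCCCCC1=CCN(C1C(=O)OC)S(=O)(=O)c1ccc(C)cc1
F5 | step 2 | henicos-1-ene | CCCCCCCCCCCCCCCCCCCC=C
F6 | step 3 | (±)-1-nitrohenicosan-2-yl methanesulfonate | CCCCCCCCCCCCCCCCCCCC(C[N+](=O)[O-])OS(C)(=O)=O
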